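Remark: the SMILES contains no stereocentre, so the target is treated as achiral 5,7,2′,4′-tetrahydroxy-6-(3-hydroxy-3-methylbutyl)isoflavone. Enol 18 is written as its chelated (Z)-tautomer, which equilibrates with the aldehyde form.

## Analysis of the target

The target is an isoflavone, 3-(2,4-dihydroxyphenyl)-5,7-dihydroxy-6-(3-hydroxy-3-methylbutyl)-4H-chromen-4-one, in which ring A is a phloroglucinol-type benzene fused to the pyranone ring C and ring B, a resorcinol unit, sits on C3. With no stereocentre, the problems are regiochemical: the hydrated prenyl chain must sit on C6, between the C5 and C7 oxygens, and not on C8, and ring C must close with ring B on C3. The sensitive groups are the four phenols, the electrophilic C2 of the chromone (ring opening by hard nucleophiles) and above all the tertiary alcohol. Under acid that alcohol ionises and is trapped by the neighbouring C5 or C7 hydroxyl as a dimethylchroman, or it eliminates, so the last deprotection has to be neutral; this points to benzyl ethers and hydrogenolysis. Both bonds that tie ring A to ring C start from neighbouring carbons: C8a carries O1 and C4a carries the C4 carbonyl, with the unsubstituted C8 beside C8a and the C5 oxygen beside C4a. This is the pattern left when a 3-alkoxyaryne takes up an oxygen nucleophile at the carbon remote from the ether and an acyl electrophile at the carbon next to it. Ring A, cut loose from ring C, is also a phenol with a mirror plane through C8a and C6, so its two ortho positions are equivalent and the C6/C8 question is settled before ring C exists.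

## Retrosynthetic reasoning

**23 to 22.** All five hydroxyl groups of 23 are traced back to benzyl ethers in 22. Cutting five O–benzyl bonds last, by catalytic hydrogenolysis, keeps acid and strong base away from the tertiary alcohol and the chromone, and one kind of protecting group needs one deprotection. The forward step must cleave four aryl benzyl ethers and one tertiary alkyl benzyl ether without saturating C2=C3.

**22 to 13 and 18.** Ring C of 22 is opened at O1–C8a and C4–C4a. Both bonds end on adjacent carbons of ring A, so ring A becomes aryne 20. O1, C2, C3, C4 and ring B stay together in the formylated arylacetate 18, which reacts as its caesium enolate 19 and whose ester carbon is the later C4. Cutting here, and not at C3–C1′ or at C2, avoids first building an ortho-hydroxy ketone on the crowded ring A, and it joins two fragments of similar size in the step that closes the ring. Aryne 20 is released from silyl triflate 13. The forward reaction needs the oxygen of 19 to go to C8a and the anion 21 at C4a to acylate; the C5 ether beside the triple bond should enforce this.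

**13 to 9 to 8.** The C–Si and O–S bonds of 13 are removed. The silyl group on the later C4a comes by oxygen-to-carbon migration in aryllithium 11, made from silyl ether 10 of bromophenol 9, and phenolate 12 is trapped as the triflate. Bromide 9 is cut at C–Br to phenol 8. Because 8 is mirror-symmetric, bromination at either ortho position gives the same compound, which fixes the chain at the later C6.

**8 to 7 to 6 to 5.** These are functional-group changes. Phenol 8 comes from silyl ether 7 by desilylation; the silyl group on this one oxygen, against benzyl on the others, is what lets it become the triflate. Ether 7 comes from tertiary alcohol 6 by O-benzylation. The chain oxygen must be capped with a fluoride-stable group, since a free or silylated alcohol would supply a proton or an alkoxide in the key step. Alcohol 6 comes from prenyl arene 5 by Markovnikov hydration.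

**5 to 2 and 3, and 2 to 1.** The ring–chain bond is cut: 5 arises from aryllithium 4 and allylic bromide 3. The carbon to be metalated in 2 lies between two ether oxygens, and the bulky silyl ether of 2, made from commercial 1, shields the other two positions.

**18 to 16 to 15 to 14.** The later C2–C3 bond is cut by a retro-Claisen step: 18 comes from arylacetate 16 by C-formylation, which passes through sodium enolate 17. Ester 16 comes from diphenol 15, and 15 from acid 14. Ring B thus enters with both oxygens in place and needs no regiochemical decision.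

## Alternatives that were turned down

**Alternative 1:** Ring A is built last by cutting C7–C8 and C5–C6.
- **Disconnection:** this leaves the pyranone ester A2, which already holds ring C and ring B, and the lactone A3. The lactone carbonyl carbon becomes C7, its α-carbon C6, and the rest of its ring the chain with the tertiary oxygen.
- **Forward key step:** excess LiN(iPr)2 deprotonates the 2-methyl group of A2. The carbanion opens A3 by Claisen acylation, a Dieckmann reaction onto the neighbouring ester of A2 follows, and tautomerisation gives the aromatic diol A1.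
- **For:** it is highly convergent, the chain cannot end up on the wrong carbon, and the tertiary alcohol appears unprotected. Only two benzyl ethers remain to be removed. On protecting-group economy and on steps after the key step it is at least as good as the chosen route.
- **Against:** A3 is enolisable and the lithiated methyl group is a strong base, so proton transfer competes with acylation. The Dieckmann closure must occur at the less acidic, chain-bearing carbon of a polyanion, onto a hindered ester. Amide base and the liberated alkoxide can add to the electron-poor pyranone of A2 and open it. A2 is itself a multistep target.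
- **Comparison:** the chosen route pays with five benzyl ethers, but each new bond joins one clearly defined nucleophile and one non-enolisable electrophile, and both fragments come from ordinary aromatic chemistry.

**Alternative 2:** Ring C is closed at C3–C4, at the oxidation level of a 3-hydroxyisoflavanone.
- **Disconnection:** the precursor is keto aldehyde A5. Its aldehyde carbon on ring A is the later C4, and the aryl ketone hanging from O1 through the C2 methylene is the later C3.
- **Forward key step:** a triazolium-derived N-heterocyclic carbene with an amine base turns the aldehyde of A5 into an acyl anion equivalent, which adds to the ketone (6-exo-trig) and gives racemic A4. Dehydration across C2–C3 and hydrogenolysis would follow.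
- **For:** the intramolecular aldehyde–ketone benzoin reaction to 3-hydroxychroman-4-ones is established, so on precedent this route is stronger than the chosen one. A5 could be reached from phenol 8 by ortho-formylation and O-alkylation, so the C6/C8 question is solved the same way.
- **Against:** the aldehyde of A5 is flanked by two ortho oxygens, hindered and electron-rich, which slows carbene addition. The base can instead enolise the ketone at the C2 methylene, and intramolecular aldol condensation onto the aldehyde then closes a five-membered ring in place of ring C. The step creates a stereocentre the target lacks, and it must be erased by dehydrating a tertiary alcohol, under conditions that threaten the tertiary benzyl ether. From 8 it needs five operations (formylation, alkylation, benzoin, dehydration, hydrogenolysis) against four.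
- **Comparison:** the chosen route reaches the chromone oxidation level in the ring-closing step itself and needs no redox or elimination correction, at the price of an unprecedented partner.

**Alternative 3:** Ring B is built last on a finished chromone.
- **Disconnection:** C2′–C3′, C4′–C5′ and C1′–C2′ are cut, which leads to the dienyl diazo ketone A7, which already carries rings A and C, and the siloxyalkyne A8.
- **Forward key step:** irradiation of A7 causes Wolff rearrangement. A [2+2] cycloaddition with A8, four-electron ring opening, six-electron electrocyclisation and tautomerisation then give the phenol A6.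
- **For:** the substitution pattern of ring B is fixed by construction, and its two oxygens come out differentiated (free 2′-OH, 4′-silyl ether). The chosen route cannot do this, although the target does not need it. The benzannulation is known chemistry.
- **Against:** it builds the simplest part of the molecule, a resorcinol ring available in commercial arylacetic acids, by the most elaborate sequence. A7 requires the complete ring A chromone first (C-acylation of ring A, formylative closure of ring C, olefination, diazo transfer), a long linear sequence. The chromone is a strong chromophore with an electrophilic C2 conjugated to the diazo enone, so photochemical side reactions are likely. Two deprotections follow the key step.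
- **Comparison:** the chosen route is shorter and convergent; Alternative 3 would be better only if the ring B oxygens had to be told apart.

Key step: step 11

## Route

Step 1
Reactants: 1 3,5-bis(benzyloxy)phenol
Product: 2 [3,5-bis(benzyloxy)phenoxy]tri(propan-2-yl)silane
Conditions: TIPSCl, imidazole, DMF, rt
Reagents that add atoms: triisopropylsilyl chloride, CC(C)[Si](Cl)(C(C)C)C(C)C
Why: O-silylation of a phenol; the bulky silyl ether marks this oxygen as different from the benzyl ethers and shields both ortho positions for the metalation that follows.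

Step 2
Reactants: 2 [3,5-bis(benzyloxy)phenoxy]tri(propan-2-yl)silane; 3 1-bromo-3-methylbut-2-ene
Product: 5 [3,5-bis(benzyloxy)-4-(3-methylbut-2-en-1-yl)phenoxy]tri(propan-2-yl)silane, via aryllithium 4 (not isolated)
Conditions: nBuLi, THF, 0 °C; then 3, −78 °C to rt
Reagents that add atoms: none
Why: Directed ortho-metalation at the hydrogen between the two coordinating benzyloxy groups, the most acidic ring position, while the sites beside the bulky, weakly coordinating silyl ether are blocked; the aryllithium then displaces bromide at the primary allylic carbon (SN2).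

Step 3
Reactants: 5 [3,5-bis(benzyloxy)-4-(3-methylbut-2-en-1-yl)phenoxy]tri(propan-2-yl)silane
Product: 6 4-{2,6-bis(benzyloxy)-4-[tri(propan-2-yl)silyloxy]phenyl}-2-methylbutan-2-ol
Conditions: Co(acac)2 (cat.), PhSiH3, O2 (1 atm), THF, rt
Reagents that add atoms: dioxygen, O=O
Why: Mukaiyama hydration: hydrogen-atom transfer to the less substituted alkene carbon, trapping of the tertiary radical by O2 and reduction of the peroxide give the Markovnikov tertiary alcohol under neutral conditions that leave benzyl and silyl ethers alone.

Step 4
Reactants: 6 4-{2,6-bis(benzyloxy)-4-[tri(propan-2-yl)silyloxy]phenyl}-2-methylbutan-2-ol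
Product: 7 {3,5-bis(benzyloxy)-4-[3-(benzyloxy)-3-methylbutyl]phenoxy}tri(propan-2-yl)silane
Conditions: NaH, BnBr, Bu4NI (cat.), THF, 60 °C
Reagents that add atoms: benzyl bromide, BrCc1ccccc1
Why: Williamson etherification of the tertiary alkoxide; iodide catalysis and heating compensate for the hindered nucleophile, and in THF the aryl triisopropylsilyl ether should stay in place.

Step 5
Reactants: 7 {3,5-bis(benzyloxy)-4-[3-(benzyloxy)-3-methylbutyl]phenoxy}tri(propan-2-yl)silane
Product: 8 3,5-bis(benzyloxy)-4-[3-(benzyloxy)-3-methylbutyl]phenol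
Conditions: Bu4NF, THF, 0 °C; aq. NH4Cl
Reagents that add atoms: none
Why: Fluoride-induced cleavage of the aryl silyl ether, driven by the Si–F bond; the benzyl ethers are inert, and the product is the mirror-symmetric phenol with two equivalent ortho positions.

Step 6
Reactants: 8 3,5-bis(benzyloxy)-4-[3-(benzyloxy)-3-methylbutyl]phenol
Product: 9 3,5-bis(benzyloxy)-2-bromo-4-[3-(benzyloxy)-3-methylbutyl]phenol
Conditions: NBS (1.0 equiv), CH2Cl2, −78 to 0 °C
Reagents that add atoms: N-bromosuccinimide, O=C1CCC(=O)N1Br
Why: Electrophilic aromatic bromination of a strongly activated phenol; the only free ring positions are the two equivalent carbons ortho to the hydroxyl, so one equivalent at low temperature should give a single monobromide.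

Step 7
Reactants: 9 3,5-bis(benzyloxy)-2-bromo-4-[3-(benzyloxy)-3-methylbutyl]phenol
Product: 13 3,5-bis(benzyloxy)-4-[3-(benzyloxy)-3-methylbutyl]-2-(trimethylsilyl)phenyl trifluoromethanesulfonate, via trimethylsilyl ether 10 (not isolated), via aryllithium 11 (not isolated), via lithium phenolate 12 (not isolated)
Conditions: HMDS, THF, 70 °C, then concentrate; nBuLi, THF, −100 to −78 °C; then Tf2O, −100 °C to rt
Reagents that add atoms: hexamethyldisilazane, C[Si](C)(C)N[Si](C)(C)C; trifluoromethanesulfonic anhydride, O=S(=O)(OS(=O)(=O)C(F)(F)F)C(F)(F)F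
Why: O-silylation, bromine–lithium exchange and retro-Brook (oxygen-to-carbon) silyl shift give the ortho-silyl phenolate, which is triflated on oxygen; this is the standard entry to 2-(trimethylsilyl)aryl triflates, and exchange at −100 °C outruns deprotonation of the benzylic ether positions.

Step 8
Reactants: 14 2,4-dihydroxyphenylacetic acid
Product: 15 methyl 2-(2,4-dihydroxyphenyl)acetate
Conditions: MeOH, H2SO4 (cat.), reflux
Reagents that add atoms: methanol, CO
Why: Fischer esterification in excess methanol; any benzofuranone formed by lactonisation is reopened to the methyl ester under the same conditions.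

Step 9
Reactants: 15 methyl 2-(2,4-dihydroxyphenyl)acetate
Product: 16 methyl 2-[2,4-bis(benzyloxy)phenyl]acetate
Conditions: BnBr, K2CO3, DMF, rt
Reagents that add atoms: benzyl bromide, BrCc1ccccc1
Why: Williamson O-benzylation of both phenols; carbonate is too weak a base to alkylate the ester α-carbon.

Step 10
Reactants: 16 methyl 2-[2,4-bis(benzyloxy)phenyl]acetate
Product: 18 methyl (Z)-2-[2,4-bis(benzyloxy)phenyl]-3-hydroxyprop-2-enoate, via sodium enolate 17 (not isolated)
Conditions: NaH, HCO2Me, THF, 0 °C to rt; then 1 M HCl
Reagents that add atoms: methyl formate, COC=O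
Why: Crossed Claisen condensation (C-formylation) of an arylacetate with a non-enolisable formate, driven by formation of the stabilised enolate; acidification gives the hydrogen-bonded (Z)-enol, which is isolated and purified as such.

Step 11
Reactants: 18 methyl (Z)-2-[2,4-bis(benzyloxy)phenyl]-3-hydroxyprop-2-enoate; 13 3,5-bis(benzyloxy)-4-[3-(benzyloxy)-3-methylbutyl]-2-(trimethylsilyl)phenyl trifluoromethanesulfonate
Product: 22 5,7-bis(benzyloxy)-6-[3-(benzyloxy)-3-methylbutyl]-3-[2,4-bis(benzyloxy)phenyl]-4H-chromen-4-one, via caesium enolate 19 (not isolated), via aryne 20 (not isolated), via aryl anion 21 (not isolated)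
Conditions: CsF (4 equiv), THF, 65 °C
Reagents that add atoms: none
Why: Proposed new method: fluoride, acting first as a base, converts the acidic enol 18 into caesium enolate 19 and then attacks silicon of 13, so that triflate leaves and aryne 20 forms with its triple bond between the later C4a and C8a. The C5 benzyloxy group beside the triple bond polarises it, so the enolate oxygen of 19 adds at the remote carbon C8a and the charge develops at C4a, next to the inductively stabilising ether. The aryl anion 21 lies cis to the ester across the enol ether double bond and attacks the ester carbonyl in a 6-exo-trig closure; methoxide leaves, takes up the proton that 18 gave up, and ring C is closed, so that O1–C8a and C4–C4a form in one operation. The closest known reaction type is the fluoride-induced annulation of arynes with methyl salicylates to xanthones (O-arylation, then acylation of the aryl anion), which is run on the free phenol under these same conditions; here the enol of a formylated ester takes the place of the phenol. No stereocentre is formed. The step needs regioselectivity on the aryne, which the C5 ether and the unhindered C8–H side secure, and O- over C-arylation of the ambident enolate, which is favoured because the carbon terminus is fully substituted and screened by the ortho-benzyloxyaryl group while the formyl oxygen is exposed. THF offers no acidic C–H bond and the excess of CsF keeps 18 in its enolate form, so proton transfer to 21 should be slower than the intramolecular acylation.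

Step 12
Reactants: 22 5,7-bis(benzyloxy)-6-[3-(benzyloxy)-3-methylbutyl]-3-[2,4-bis(benzyloxy)phenyl]-4H-chromen-4-one
Product: 23 3-(2,4-dihydroxyphenyl)-5,7-dihydroxy-6-(3-hydroxy-3-methylbutyl)-4H-chromen-4-one
Conditions: H2 (1 atm), Pd/C, EtOAc/MeOH, rt
Reagents that add atoms: none
Why: Catalytic hydrogenolysis of four aryl benzyl ethers and one tertiary alkyl benzyl ether under neutral conditions; the conjugated, trisubstituted C2=C3 bond of the chromone should reduce far more slowly than the O–benzyl bonds cleave, so the reaction is stopped once hydrogen uptake for five benzyl groups is complete.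

## Compound list

1 | 3,5-bis(benzyloxy)phenol | Oc1cc(OCc2ccccc2)cc(OCc2ccccc2)c1 | starting material
2 | [3,5-bis(benzyloxy)phenoxy]tri(propan-2-yl)silane | CC(C)[Si](Oc1cc(OCc2ccccc2)cc(OCc2ccccc2)c1)(C(C)C)C(C)C | intermediate
3 | 1-bromo-3-methylbut-2-ene | CC(C)=CCBr | starting material
4 | {2,6-bis(benzyloxy)-4-[tri(propan-2-yl)silyloxy]phenyl}lithium | [Li]c1c(OCc2ccccc2)cc(O[Si](C(C)C)(C(C)C)C(C)C)cc1OCc1ccccc1 | intermediate
5 | [3,5-bis(benzyloxy)-4-(3-methylbut-2-en-1-yl)phenoxy]tri(propan-2-yl)silane | CC(C)=CCc1c(OCc2ccccc2)cc(O[Si](C(C)C)(C(C)C)C(C)C)cc1OCc1ccccc1 | intermediate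
6 | 4-{2,6-bis(benzyloxy)-4-[tri(propan-2-yl)silyloxy]phenyl}-2-methylbutan-2-ol | CC(C)(O)CCc1c(OCc2ccccc2)cc(O[Si](C(C)C)(C(C)C)C(C)C)cc1OCc1ccccc1 | intermediate
7 | {3,5-bis(benzyloxy)-4-[3-(benzyloxy)-3-methylbutyl]phenoxy}tri(propan-2-yl)silane | CC(C)(OCc1ccccc1)CCc1c(OCc2ccccc2)cc(O[Si](C(C)C)(C(C)C)C(C)C)cc1OCc1ccccc1 | intermediate
8 | 3,5-bis(benzyloxy)-4-[3-(benzyloxy)-3-methylbutyl]phenol | CC(C)(OCc1ccccc1)CCc1c(OCc2ccccc2)cc(O)cc1OCc1ccccc1 | intermediate
9 | 3,5-bis(benzyloxy)-2-bromo-4-[3-(benzyloxy)-3-methylbutyl]phenol | CC(C)(OCc1ccccc1)CCc1c(OCc2ccccc2)cc(O)c(Br)c1OCc1ccccc1 | intermediate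
10 | {3,5-bis(benzyloxy)-2-bromo-4-[3-(benzyloxy)-3-methylbutyl]phenoxy}trimethylsilane | CC(C)(OCc1ccccc1)CCc1c(OCc2ccccc2)cc(O[Si](C)(C)C)c(Br)c1OCc1ccccc1 | intermediate
11 | {2,4-bis(benzyloxy)-3-[3-(benzyloxy)-3-methylbutyl]-6-(trimethylsilyloxy)phenyl}lithium | CC(C)(OCc1ccccc1)CCc1c(OCc2ccccc2)cc(O[Si](C)(C)C)c([Li])c1OCc1ccccc1 | intermediate
12 | lithium 3,5-bis(benzyloxy)-4-[3-(benzyloxy)-3-methylbutyl]-2-(trimethylsilyl)phenolate | CC(C)(OCc1ccccc1)CCc1c(OCc2ccccc2)cc([O-])c([Si](C)(C)C)c1OCc1ccccc1.[Li+] | intermediate
13 | 3,5-bis(benzyloxy)-4-[3-(benzyloxy)-3-methylbutyl]-2-(trimethylsilyl)phenyl trifluoromethanesulfonate | CC(C)(OCc1ccccc1)CCc1c(OCc2ccccc2)cc(OS(=O)(=O)C(F)(F)F)c([Si](C)(C)C)c1OCc1ccccc1 | intermediate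
14 | 2,4-dihydroxyphenylacetic acid | OC(=O)Cc1ccc(O)cc1O | starting material
15 | methyl 2-(2,4-dihydroxyphenyl)acetate | COC(=O)Cc1ccc(O)cc1O | intermediate
16 | methyl 2-[2,4-bis(benzyloxy)phenyl]acetate | COC(=O)Cc1ccc(OCc2ccccc2)cc1OCc1ccccc1 | intermediate
17 | sodium (Z)-2-[2,4-bis(benzyloxy)phenyl]-3-methoxy-3-oxoprop-1-en-1-olate | COC(=O)/C(=C\[O-])c1ccc(OCc2ccccc2)cc1OCc1ccccc1.[Na+] | intermediate
18 | methyl (Z)-2-[2,4-bis(benzyloxy)phenyl]-3-hydroxyprop-2-enoate | COC(=O)/C(=C\O)c1ccc(OCc2ccccc2)cc1OCc1ccccc1 | intermediate
19 | caesium (Z)-2-[2,4-bis(benzyloxy)phenyl]-3-methoxy-3-oxoprop-1-en-1-olate | COC(=O)/C(=C\[O-])c1ccc(OCc2ccccc2)cc1OCc1ccccc1.[Cs+] | intermediate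
20 | 3,5-bis(benzyloxy)-4-[3-(benzyloxy)-3-methylbutyl]-1,2-didehydrobenzene (the aryne) | CC(C)(OCc1ccccc1)CCC1=C(OCc2ccccc2)C#CC=C1OCc1ccccc1 | intermediate
21 | methyl (Z)-3-{3,5-bis(benzyloxy)-4-[3-(benzyloxy)-3-methylbutyl]-2-caesiophenoxy}-2-[2,4-bis(benzyloxy)phenyl]prop-2-enoate (the aryl anion as its caesium derivative) | CC(C)(OCc1ccccc1)CCc1c(OCc2ccccc2)cc(O/C=C(\C(=O)OC)c2ccc(OCc3ccccc3)cc2OCc2ccccc2)c([Cs])c1OCc1ccccc1 | intermediate
22 | 5,7-bis(benzyloxy)-6-[3-(benzyloxy)-3-methylbutyl]-3-[2,4-bis(benzyloxy)phenyl]-4H-chromen-4-one | CC(C)(OCc1ccccc1)CCc1c(OCc2ccccc2)cc2occ(-c3ccc(OCc4ccccc4)cc3OCc3ccccc3)c(=O)c2c1OCc1ccccc1 | intermediate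
23 | 3-(2,4-dihydroxyphenyl)-5,7-dihydroxy-6-(3-hydroxy-3-methylbutyl)-4H-chromen-4-one (luteone hydride) | CC(C)(O)CCc1c(O)cc2occ(-c3ccc(O)cc3O)c(=O)c2c1O | target

## Step count and risks

Total step count: 12. Longest linear sequence: 9 steps (steps 1 to 7, 11 and 12); steps 8 to 10 form the second branch.

**Step 11 (key step).**
- What may go wrong: C-arylation of the ambident enolate, after which the aryl anion attacks the formyl group and the aryne is formally inserted into the C–CHO bond. The aryl anion may be protonated, by hydrogen difluoride or by enol not yet deprotonated, before it cyclises. The enolate may react through its E-geometry, from which the anion cannot reach the ester. Liberated methoxide may attack the aryne or C2 of the product.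
- Fallback, by known chemistry, from 9 to 22: bromophenol 9 is deprotonated with MeLi, exchanged with tBuLi at −78 °C and acylated with N-methoxy-N-methylacetamide, giving 1-{2,4-bis(benzyloxy)-3-[3-(benzyloxy)-3-methylbutyl]-6-hydroxyphenyl}ethan-1-one F1. Condensation with N,N-dimethylformamide dimethyl acetal gives (E)-1-{2,4-bis(benzyloxy)-3-[3-(benzyloxy)-3-methylbutyl]-6-hydroxyphenyl}-3-(dimethylamino)prop-2-en-1-one F2. Iodine closes this to 5,7-bis(benzyloxy)-6-[3-(benzyloxy)-3-methylbutyl]-3-iodo-4H-chromen-4-one F3. Suzuki–Miyaura coupling with purchased 2,4-bis(benzyloxy)phenylboronic acid (OB(O)c1ccc(OCc2ccccc2)cc1OCc1ccccc1; Pd(PPh3)4, Na2CO3, DME/H2O) returns to 22.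

**Step 2.**
- What may go wrong: deprotonation at a benzylic O–CH2 position followed by 1,2-Wittig rearrangement, metalation beside the silyl ether followed by silyl migration, or allylic transposition (SN2′) in the alkylation.
- Fallback, from 1 to 6, replacing the lithiation by electrophilic substitution: Vilsmeier–Haack formylation of 1 (POCl3, DMF) para to the hydroxyl gives 2,6-bis(benzyloxy)-4-hydroxybenzaldehyde F4. Silylation (TIPSCl, imidazole) gives 2,6-bis(benzyloxy)-4-[tri(propan-2-yl)silyloxy]benzaldehyde F5. Wittig reaction with 1-(triphenylphosphoranylidene)propan-2-one in hot toluene gives (E)-4-{2,6-bis(benzyloxy)-4-[tri(propan-2-yl)silyloxy]phenyl}but-3-en-2-one F6. Conjugate reduction with [(Ph3P)CuH]6 gives 4-{2,6-bis(benzyloxy)-4-[tri(propan-2-yl)silyloxy]phenyl}butan-2-one F7. Addition of MeMgBr returns to 6, which also bypasses step 3.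

**Step 4.**
- What may go wrong: incomplete alkylation of the hindered tertiary alkoxide, or loss of the aryl silyl group under the basic conditions followed by benzylation of the phenol.
- Fallback, from 5 to 7, replacing hydration plus etherification by alkoxymercuration: 5 is treated with Hg(OAc)2 in benzyl alcohol/THF to give (acetato){1-[2,6-bis(benzyloxy)-4-(tri(propan-2-yl)silyloxy)phenyl]-3-(benzyloxy)-3-methylbutan-2-yl}mercury F8 (racemic, Markovnikov). Demercuration with NaBH4/NaOH returns to 7.

**Step 7 (and the bromination before it).**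
- What may go wrong: over-bromination in step 6; in step 7, protonation of the aryllithium before the silyl shift, lithiation at a benzylic position, or incomplete triflation of the hindered phenolate.
- Fallback, from 8 to 13, replacing halogen–metal exchange by carbamate-directed metalation (it also bypasses step 6): 8 and isopropyl isocyanate give 3,5-bis(benzyloxy)-4-[3-(benzyloxy)-3-methylbutyl]phenyl propan-2-ylcarbamate F9. In-situ N-silylation (TBSOTf, TMEDA), ortho-lithiation with nBuLi at −78 °C and quenching with Me3SiCl give 3,5-bis(benzyloxy)-4-[3-(benzyloxy)-3-methylbutyl]-2-(trimethylsilyl)phenyl propan-2-ylcarbamate F10. Cleavage with Et2NH/DBU liberates 3,5-bis(benzyloxy)-4-[3-(benzyloxy)-3-methylbutyl]-2-(trimethylsilyl)phenol F11, which is triflated in the same flask with PhNTf2 to return to 13.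

## Further compounds

F1 | step 11 | 1-{2,4-bis(benzyloxy)-3-[3-(benzyloxy)-3-methylbutyl]-6-hydroxyphenyl}ethan-1-one | CC(=O)c1c(O)cc(OCc2ccccc2)c(CCC(C)(C)OCc2ccccc2)c1OCc1ccccc1
F2 | step 11 | (E)-1-{2,4-bis(benzyloxy)-3-[3-(benzyloxy)-3-methylbutyl]-6-hydroxyphenyl}-3-(dimethylamino)prop-2-en-1-one | CN(C)/C=C/C(=O)c1c(O)cc(OCc2ccccc2)c(CCC(C)(C)OCc2ccccc2)c1OCc1ccccc1
F3 | step 11 | 5,7-bis(benzyloxy)-6-[3-(benzyloxy)-3-methylbutyl]-3-iodo-4H-chromen-4-one | CC(C)(OCc1ccccc1)CCc1c(OCc2ccccc2)cc2occ(I)c(=O)c2c1OCc1ccccc1
F4 | step 2 | 2,6-bis(benzyloxy)-4-hydroxybenzaldehyde | O=Cc1c(OCc2ccccc2)cc(O)cc1OCc1ccccc1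
F5 | step 2 | 2,6-bis(benzyloxy)-4-[tri(propan-2-yl)silyloxy]benzaldehyde | O=Cc1c(OCc2ccccc2)cc(O[Si](C(C)C)(C(C)C)C(C)C)cc1OCc1ccccc1
F6 | step 2 | (E)-4-{2,6-bis(benzyloxy)-4-[tri(propan-2-yl)silyloxy]phenyl}but-3-en-2-one | CC(=O)/C=C/c1c(OCc2ccccc2)cc(O[Si](C(C)C)(C(C)C)C(C)C)cc1OCc1ccccc1
F7 | step 2 | 4-{2,6-bis(benzyloxy)-4-[tri(propan-2-yl)silyloxy]phenyl}butan-2-one | CC(=O)CCc1c(OCc2ccccc2)cc(O[Si](C(C)C)(C(C)C)C(C)C)cc1OCc1ccccc1
F8 | step 4 | (acetato){1-[2,6-bis(benzyloxy)-4-(tri(propan-2-yl)silyloxy)phenyl]-3-(benzyloxy)-3-methylbutan-2-yl}mercury, racemic | CC(C)(OCc1ccccc1)C([Hg]OC(C)=O)Cc1c(OCc2ccccc2)cc(O[Si](C(C)C)(C(C)C)C(C)C)cc1OCc1ccccc1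
F9 | step 7 | 3,5-bis(benzyloxy)-4-[3-(benzyloxy)-3-methylbutyl]phenyl propan-2-ylcarbamate | CC(C)NC(=O)Oc1cc(OCc2ccccc2)c(CCC(C)(C)OCc2ccccc2)c(OCc2ccccc2)c1
F10 | step 7 | 3,5-bis(benzyloxy)-4-[3-(benzyloxy)-3-methylbutyl]-2-(trimethylsilyl)phenyl propan-2-ylcarbamate | CC(C)NC(=O)Oc1cc(OCc2ccccc2)c(CCC(C)(C)OCc2ccccc2)c(OCc2ccccc2)c1[Si](C)(C)C
F11 | step 7 | 3,5-bis(benzyloxy)-4-[3-(benzyloxy)-3-methylbutyl]-2-(trimethylsilyl)phenol | CC(C)(OCc1ccccc1)CCc1c(OCc2ccccc2)cc(O)c([Si](C)(C)C)c1OCc1ccccc1
A1 | alternative 1 | 3-[2,4-bis(benzyloxy)phenyl]-5,7-dihydroxy-6-(3-hydroxy-3-methylbutyl)-4H-chromen-4-one | CC(C)(O)CCc1c(O)cc2occ(-c3ccc(OCc4ccccc4)cc3OCc3ccccc3)c(=O)c2c1O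
A2 | alternative 1 | methyl 5-[2,4-bis(benzyloxy)phenyl]-2-methyl-4-oxo-4H-pyran-3-carboxylate | COC(=O)c1c(C)occ(-c2ccc(OCc3ccccc3)cc2OCc2ccccc2)c1=O
A3 | alternative 1 | 6,6-dimethyltetrahydro-2H-pyran-2-one | CC1(C)CCCC(=O)O1
A4 | alternative 2 | 5,7-bis(benzyloxy)-6-[3-(benzyloxy)-3-methylbutyl]-3-[2,4-bis(benzyloxy)phenyl]-3-hydroxychroman-4-one, racemic | CC(C)(OCc1ccccc1)CCc1c(OCc2ccccc2)cc2OCC(O)(c3ccc(OCc4ccccc4)cc3OCc3ccccc3)C(=O)c2c1OCc1ccccc1
A5 | alternative 2 | 2-{2-[2,4-bis(benzyloxy)phenyl]-2-oxoethoxy}-4,6-bis(benzyloxy)-5-[3-(benzyloxy)-3-methylbutyl]benzaldehyde | O=Cc1c(OCC(=O)c2ccc(OCc3ccccc3)cc2OCc2ccccc2)cc(OCc2ccccc2)c(CCC(C)(C)OCc2ccccc2)c1OCc1ccccc1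
A6 | alternative 3 | 5,7-bis(benzyloxy)-6-[3-(benzyloxy)-3-methylbutyl]-3-{2-hydroxy-4-[tri(propan-2-yl)silyloxy]phenyl}-4H-chromen-4-one | CC(C)(OCc1ccccc1)CCc1c(OCc2ccccc2)cc2occ(-c3ccc(O[Si](C(C)C)(C(C)C)C(C)C)cc3O)c(=O)c2c1OCc1ccccc1
A7 | alternative 3 | 5,7-bis(benzyloxy)-6-[3-(benzyloxy)-3-methylbutyl]-3-[(E)-4-diazo-3-oxobut-1-en-1-yl]-4H-chromen-4-one | CC(C)(OCc1ccccc1)CCc1c(OCc2ccccc2)cc2occ(/C=C/C(=O)C=[N+]=[N-])c(=O)c2c1OCc1ccccc1
A8 | alternative 3 | (ethynyloxy)tri(propan-2-yl)silane | C#CO[Si](C(C)C)(C(C)C)C(C)C
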